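## Analysis of the target

The target is a furanoheliangolide (germacrane numbering throughout) whose α-methylene lactone has been built out into a spiro-cyclohexene. Its core is the ten-membered carbocycle C1–C10 with an oxygen bridge between C3 and C10: O, C3, C2, C1 and C10 form a 3(2H)-furanone, and the remaining atoms form a nine-membered oxacycle that holds the (Z)-C4=C5 alkene. A γ-lactone (O–C6, C7, C11, C12) is fused at C6–C7, C8 carries an angelate, and C11 is the spiro atom of a cyclohexene in which C13 and C4′ are the two CH2 groups on C11 and C3′, next to C4′, bears the 4-methylpent-3-enyl chain; formally this ring is the [4+2] adduct of an α-methylene lactone and a 2-alkylbuta-1,3-diene in the 1,3 ("meta") sense. The five stereocentres are C6 (S), C7 (R), C8 (R), C10 (R) and C11 (S). C5 and C8 are cis on the lactone, the C6 and C8 oxygens are 1,3-syn and both anti to C11 along the C5–C9 chain, the C8 and C10 oxygens are 1,3-anti, and C4′ is trans to C8. Sensitive groups are the angelate (Z/E isomerisation, Michael addition), the cross-conjugated dienone, the acid-sensitive 1,5-diene of the side chain, the β-oxygenated C8–C10 segment (elimination with base) and the lactone, which can migrate to O8 once that hydroxyl is free. The hard points are two quaternary stereocentres in different rings, a strained medium ring with a Z-trisubstituted alkene, a cis-lactone that substrate control does not favour, and a cyclohexene substitution pattern opposite to the normal Diels–Alder orientation. The plan turns on C10, a fully substituted carbon bearing the C14 methyl, C9 and the ring oxygen and bonded to the C1 ketone inside the furanone: this is the pattern that remains when a ketone oxygen closes onto an alkyne and a methyl group moves over from the neighbouring carbinol carbon.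

## Retrosynthetic reasoning

**C8–O ester.** Target 39 is traced to alcohol 36 and angelic acid 37. The angelate is the most fragile group, so it is attached last. Forward, a hindered secondary alcohol must be acylated without Z/E leakage and without lactone migration to O8.

**C4=C5.** 36 comes from silyl ether 35, and the alkene of 35 is cut to aldehyde 31 by way of aldol 33. C4 is the γ-carbon of the vinylogous ester O–C3=C2–C1=O and the only acidic CH2 left, because the lactone α-carbon is quaternary. The cut removes the strained ring and the dienone together. Forward, a vinylogous aldol addition must close the nine-membered oxacycle, and the dehydration must give the Z alkene, which the ring geometry demands.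

**Lactone C12–O6 and C6–H.** 31 is the hydrolysed form of acetal 30; 30 is opened to hydroxy amide 29, which is traced to ketone 28. Placing a carbonyl at C6 is what makes C7 nucleophilic in the next cut. Forward, hydride must reach C6 on the face that puts O6 anti to C11 (the cis-lactone). This runs against the preference of the C7 centre, so reagent control is needed. O8 must be blocked as a silyl ether (28 from 27), because O8 is also γ to C12 and would otherwise compete with O6 for the lactone.

**C7–C8.** 27 is cut into furanone aldehyde 8 and keto amide 25. C8 is an aldehyde, and the C6 ketone enolises towards C7, because the C5 acetal methine is not deprotonated by a boron halide and an amine and C11 is quaternary. Forward, an anti aldol sets C7 and C8 together. Neither partner has a centre that can choose the face (C10 is 1,3 to C8, and the two ring methylenes on C11 differ only far from C7), so the ligands on boron must do it.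

**Furanone ring: O–C3 and C10–C14.** 8 is the free aldehyde of acetal 7. 7 is traced to the isomeric ketol 6 by breaking O–C3 and moving the C14 methyl from C10 back to C1. A quaternary ether carbon next to a ketone thus becomes a tertiary propargylic alcohol next to a ketone, which is easy to assemble. Forward, a π-acid must make the ketone oxygen add to the alkyne and the methyl migrate with transfer of chirality.

**Ketol 6.** 6 is cut at C10–C9 into Weinreb amide 4 and Grignard reagent 5; 4 comes from ester 3, and 3 from ethyl pyruvate 1 and but-1-yne 2 (C1–C2 bond). The only stereocentre of this fragment is set catalytically.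

**Keto amide 25.** 25 is traced through alcohol 24 to lactone 23, and through 22 and 21 to trityl ether 20. The cyclohexene of 20 is cut at C2′=C3′ (ring-closing metathesis) to diene 19. The C11–C4′ and C11–C13 bonds are then cut in turn, giving 17, lactone 14, iodide 15 and bromide 13 (from alcohol 12, from 9 and 10). A Diels–Alder construction would place the side chain 1,4 to C11, whereas the target has it 1,3; two alkylations and a metathesis fix the pattern. C11 is set trans to the C6 substituent of 14, and that C6 centre is spent afterwards when it is oxidised to the ketone.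

## Alternatives that were turned down

Alternative 1: The cyclohexene is cut at C11–C4′ inside a preformed lactone. Forward, a lithium amide base forms the C11 enolate, which displaces a (Z)-allylic bromide of its own side chain on the face away from the C7 substituent and gives spirolactone A1. In its favour, the 1,3 pattern of the cyclohexene is fixed by the position of the leaving group, and C11 is set directly from C7 in one ring-forming step. Against it, C6 of A1 is an unsubstituted O–CH2, so C5 and the C6 stereocentre are missing: the lactone would later have to be opened, C6 oxidised, C5 added and the ring closed again cis. The C8 side chain of A1 ends in a terminal alkene, so the quaternary C10, the furanone and the macrocycle are all left for a late and crowded stage. On C11 this plan is at least as good as the chosen one, which uses the same anti-alkylation principle but against a C6 substituent that is sacrificed afterwards. What the chosen strategy offers in its place is a key step that settles C10 and the whole furanone from a three-step precursor.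

Alternative 2: The O–C10 bond is cut, which reverses a biomimetic oxa-bridging. Forward, mild acid lets the C3 ketone oxygen open a C1–C10 epoxide at C10 with inversion, and loss of a C2 proton gives the dienol ether A2. In its favour, this is probably the biosynthetic path, it forms the O–C10 bond and the C10 centre late, and it needs no protecting groups. Against it, A2 still has C1 as a carbinol beside an acid-labile dienol ether, and C11 is still an exocyclic methylene. The cyclohexene would therefore need a late Diels–Alder reaction of A2 with myrcene A3, and the normal orientation of A3 in such a cycloaddition gives the 1,4 isomer, not the 1,3 pattern of the target. The substrate of the key step is itself a ten-membered lactone with the Z alkene, the cis-lactone and an epoxide whose face selection in a flexible ring decides C10, so the macrocycle problem is moved, not solved. This plan is stronger in step count once the macrocycle exists. The chosen strategy gives instead an unambiguous C10 configuration from an acyclic asymmetric step and builds the cyclohexene with defined regiochemistry.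

Alternative 3: C3–C4, C2–C3 and O–C3 are cut, with carbon monoxide A5 as C3. Forward, a carbonylative Sonogashira coupling of a (Z)-alkenyl iodide, A5 and a tertiary propargylic alcohol gives a 4-hydroxy-2-ynone, and a secondary amine followed by water closes furanone A4. In its favour, the plan is convergent and the Z geometry of C4=C5 comes from the iodide, so no medium-ring condensation and dehydration are needed. Against it, A4 carries C8 as an ester and C6 as a silyl ether: C7, the lactone and the spiro ring must then be attached to a base- and nucleophile-sensitive dienone, and the ester must be reduced beside the furanone carbonyl. The macrocycle must be closed at C6–C7 or C7–C8, where two stereocentres form during the ring closure. The propargylic alcohol also needs an enantioselective alkynylation of a less activated ketone. On the C4=C5 geometry this plan is as strong or stronger. The chosen route keeps the furanone as a simple 5-ethyl furanone through the fragment union, lets ring strain fix the Z alkene, and needs no A5 under pressure.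

Key step: step 4

Assumption: in steps 1 and 18 and in the fallback to step 4 the written enantiomer of the ligand or catalyst is taken to give the drawn configuration; if its sense of induction is the opposite, its antipode is used and nothing else changes. The enantiomer of the boron reagent in step 16 is chosen so that the drawn configuration is formed.

## Route

Step 1
Reactants: 1 ethyl pyruvate; 2 but-1-yne
Product: 3 ethyl (2R)-2-hydroxy-2-methylhex-3-ynoate
Conditions: Zn(OTf)2 (cat.), (1S,2S)-2-(dimethylamino)-1-(4-nitrophenyl)-3-(tert-butyldimethylsilyloxy)propan-1-ol (cat.), Et3N, toluene, sealed vessel, 60 °C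
Reagents that add atoms: none
Why: Catalytic enantioselective alkynylation of an α-keto ester; the zinc acetylide adds to the ester-chelated ketone inside the chiral amino-alkoxide complex, which should set the tertiary carbinol as R.

Step 2
Reactants: 3 ethyl (2R)-2-hydroxy-2-methylhex-3-ynoate
Product: 4 (2R)-2-hydroxy-N-methoxy-N,2-dimethylhex-3-ynamide
Conditions: MeNH(OMe)·HCl, i-PrMgCl, THF, −20 → 0 °C
Reagents that add atoms: N,O-dimethylhydroxylamine hydrochloride, CNOC.Cl
Why: Weinreb amidation of an ester by the magnesium amide; the tertiary hydroxyl is only deprotonated and the stereocentre is not involved.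

Step 3
Reactants: 4 (2R)-2-hydroxy-N-methoxy-N,2-dimethylhex-3-ynamide; 5 (1,3-dioxolan-2-ylmethyl)magnesium bromide
Product: 6 (3R)-1-(1,3-dioxolan-2-yl)-3-hydroxy-3-methylhept-4-yn-2-one
Conditions: 5 (3 equiv), THF, 0 °C → rt; aq. NH4Cl
Reagents that add atoms: none
Why: Grignard addition to a Weinreb amide; the chelated tetrahedral intermediate stops at the ketone, and one equivalent of 5 is consumed by the hydroxyl.

Step 4
Reactants: 6 (3R)-1-(1,3-dioxolan-2-yl)-3-hydroxy-3-methylhept-4-yn-2-one
Product: 7 (2R)-2-(1,3-dioxolan-2-ylmethyl)-5-ethyl-2-methylfuran-3(2H)-one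
Conditions: PtCl2 (5 mol%), toluene, 80 °C
Reagents that add atoms: none
Why: PtCl2 binds the C2≡C3 alkyne and the C10 ketone oxygen attacks C3 in a 5-endo-dig closure, the only ring formed, giving a cyclic oxocarbenium ion at C10 with platinum on C2. The C14 methyl then shifts from C1 to C10 while the C1 hydroxyl becomes the C1 ketone (an α-ketol-type 1,2-shift), and protodemetalation at C2 releases 7 and PtCl2. The closest known reaction type is the PtCl2- or AuCl3-catalysed heterocyclisation with 1,2-alkyl migration of 2-hydroxy-2-alkynyl ketones to 3(2H)-furanones. The new C10 stereocentre is controlled by the C1 carbinol centre of 6: the five-membered cation is planar and the methyl can only cross on the face it already occupies, so (R)-6 should give (R)-7 with C9 on the opposite face. The step needs attack by the ketone oxygen and not by the acetal oxygens, which the 5-endo geometry favours because an acetal oxygen would have to close a larger ring. It also needs a single migrating group, which is secured because the other carbon on C1 (C2) is part of the new ring. Neutral conditions avoid β-elimination of the acetal.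

Step 5
Reactants: 7 (2R)-2-(1,3-dioxolan-2-ylmethyl)-5-ethyl-2-methylfuran-3(2H)-one
Product: 8 [(2R)-5-ethyl-2-methyl-3-oxo-2,3-dihydrofuran-2-yl]acetaldehyde
Conditions: TsOH·H2O (cat.), acetone–H2O (10:1), 40 °C
Reagents that add atoms: water, O
Why: Acid-catalysed acetal hydrolysis; acid is chosen because the product is a β-(acylvinyloxy) aldehyde that would eliminate with base, and it is used crude.

Step 6
Reactants: 9 5-bromo-2-methylpent-2-ene; 10 prop-2-yn-1-ol
Product: 12 6-methyl-2-methylidenehept-5-en-1-ol, via Grignard reagent 11 (not isolated)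
Conditions: Mg, THF; then 10 (0.45 equiv), CuI (10 mol%), Et2O–THF, reflux; aq. NH4Cl
Reagents that add atoms: none
Why: Copper-catalysed carbomagnesiation of propargyl alcohol; the alkoxide directs the alkyl group to the internal alkyne carbon, giving the 2-substituted allylic alcohol after protonation.

Step 7
Reactants: 12 6-methyl-2-methylidenehept-5-en-1-ol
Product: 13 2-(bromomethyl)-6-methylhepta-1,5-diene
Conditions: CBr4, PPh3, CH2Cl2, 0 °C
Reagents that add atoms: carbon tetrabromide, BrC(Br)(Br)Br
Why: Appel bromination under neutral conditions; direct and allylic displacement give the same bromide in this 2-substituted allyl system.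

Step 8
Reactants: 14 (5R)-5-[(trityloxy)methyl]oxolan-2-one; 15 4-iodobut-1-ene
Product: 17 (5R)-3-(but-3-en-1-yl)-5-[(trityloxy)methyl]oxolan-2-one (C3 epimers), via lithium enolate 16 (not isolated)
Conditions: LiN(i-Pr)2, THF, −78 °C; then 15, DMPU, −78 → −30 °C
Reagents that add atoms: none
Why: Alkylation of a lactone enolate; the C3 configuration does not matter because this centre is enolised again in the next step.

Step 9
Reactants: 17 (5R)-3-(but-3-en-1-yl)-5-[(trityloxy)methyl]oxolan-2-one; 13 2-(bromomethyl)-6-methylhepta-1,5-diene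
Product: 19 (3S,5R)-3-(but-3-en-1-yl)-3-(6-methyl-2-methylidenehept-5-en-1-yl)-5-[(trityloxy)methyl]oxolan-2-one, via lithium enolate 18 (not isolated)
Conditions: LiN(i-Pr)2, THF, −78 °C; then 13, −78 → −40 °C
Reagents that add atoms: none
Why: Second enolate alkylation; the reactive allylic bromide should enter trans to the bulky trityloxymethyl group (1,3-induction in 5-substituted butyrolactone enolates), which sets C11 with C4′ trans and C13 cis to that substituent.

Step 10
Reactants: 19 (3S,5R)-3-(but-3-en-1-yl)-3-(6-methyl-2-methylidenehept-5-en-1-yl)-5-[(trityloxy)methyl]oxolan-2-one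
Product: 20 (3R,5S)-7-(4-methylpent-3-en-1-yl)-3-[(trityloxy)methyl]-2-oxaspiro[4.5]dec-7-en-1-one
Conditions: second-generation Grubbs catalyst RuCl2(=CHPh)(PCy3)(H2IMes) (5 mol%), CH2Cl2, 40 °C
Reagents that add atoms: none
Why: Ring-closing metathesis of the monosubstituted and the 1,1-disubstituted terminal alkenes gives the trisubstituted cyclohexene; the trisubstituted side-chain alkene could only close a strained or medium ring and should not take part.

Step 11
Reactants: 20 (3R,5S)-7-(4-methylpent-3-en-1-yl)-3-[(trityloxy)methyl]-2-oxaspiro[4.5]dec-7-en-1-one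
Product: 21 (3R,5S)-3-(hydroxymethyl)-7-(4-methylpent-3-en-1-yl)-2-oxaspiro[4.5]dec-7-en-1-one
Conditions: CSA (cat.), MeOH–CH2Cl2, rt
Reagents that add atoms: none
Why: Acid-catalysed methanolysis of the trityl ether, mild enough for the 1,5-diene; the γ-lactone is favoured over the δ-isomer.

Step 12
Reactants: 21 (3R,5S)-3-(hydroxymethyl)-7-(4-methylpent-3-en-1-yl)-2-oxaspiro[4.5]dec-7-en-1-one
Product: 22 (3R,5S)-7-(4-methylpent-3-en-1-yl)-1-oxo-2-oxaspiro[4.5]dec-7-ene-3-carbaldehyde
Conditions: Dess–Martin periodinane, CH2Cl2, rt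
Reagents that add atoms: none
Why: Dess–Martin oxidation of the primary alcohol under neutral conditions; the α-acyloxy aldehyde is used crude, and any epimerisation next to the aldehyde is harmless because this centre is oxidised in step 15.

Step 13
Reactants: 22 (3R,5S)-7-(4-methylpent-3-en-1-yl)-1-oxo-2-oxaspiro[4.5]dec-7-ene-3-carbaldehyde
Product: 23 (3R,5S)-3-(dimethoxymethyl)-7-(4-methylpent-3-en-1-yl)-2-oxaspiro[4.5]dec-7-en-1-one
Conditions: HC(OMe)3, MeOH, PPTS (cat.), rt
Reagents that add atoms: methanol, CO; trimethyl orthoformate, COC(OC)OC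
Why: Acetalisation stores C5 at the aldehyde level; the acetal methine is not deprotonated under boron-mediated enolisation, so the later C6 ketone enolises towards C7.

Step 14
Reactants: 23 (3R,5S)-3-(dimethoxymethyl)-7-(4-methylpent-3-en-1-yl)-2-oxaspiro[4.5]dec-7-en-1-one
Product: 24 (1S)-1-[(2R)-2-hydroxy-3,3-dimethoxypropyl]-N-methoxy-N-methyl-3-(4-methylpent-3-en-1-yl)cyclohex-3-ene-1-carboxamide
Conditions: MeNH(OMe)·HCl, i-PrMgCl, THF, −20 → 0 °C
Reagents that add atoms: N,O-dimethylhydroxylamine hydrochloride, CNOC.Cl
Why: Aminolysis of the lactone by the magnesium amide frees the C6 hydroxyl; the crude product is oxidised at once to avoid re-lactonisation.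

Step 15
Reactants: 24 (1S)-1-[(2R)-2-hydroxy-3,3-dimethoxypropyl]-N-methoxy-N-methyl-3-(4-methylpent-3-en-1-yl)cyclohex-3-ene-1-carboxamide
Product: 25 (1S)-1-(3,3-dimethoxy-2-oxopropyl)-N-methoxy-N-methyl-3-(4-methylpent-3-en-1-yl)cyclohex-3-ene-1-carboxamide
Conditions: Dess–Martin periodinane, CH2Cl2, rt
Reagents that add atoms: none
Why: Dess–Martin oxidation to the C6 ketone; the C6 centre that directed the C11 alkylation is deliberately erased so that C7 becomes enolisable.

Step 16
Reactants: 25 (1S)-1-(3,3-dimethoxy-2-oxopropyl)-N-methoxy-N-methyl-3-(4-methylpent-3-en-1-yl)cyclohex-3-ene-1-carboxamide; 8 [(2R)-5-ethyl-2-methyl-3-oxo-2,3-dihydrofuran-2-yl]acetaldehyde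
Product: 27 (1S)-1-{(3R,4R)-5-[(2R)-5-ethyl-2-methyl-3-oxo-2,3-dihydrofuran-2-yl]-4-hydroxy-1,1-dimethoxy-2-oxopentan-3-yl}-N-methoxy-N-methyl-3-(4-methylpent-3-en-1-yl)cyclohex-3-ene-1-carboxamide, via enol borinate 26 (not isolated)
Conditions: (MenthCH2)2BCl, that is chlorobis{[5-methyl-2-(propan-2-yl)cyclohexyl]methyl}borane (the 1,2-cis-2,5-trans isomer, made from menthone and used as whichever enantiomer delivers the (3R,4R) aldol), Et3N, Et2O, −78 → 0 °C; then 8, −78 → −20 °C; MeOH, pH 7 buffer, H2O2, 0 °C
Reagents that add atoms: none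
Why: Boron-mediated anti aldol: the dialkylboron chloride with Et3N should give the (E)-enol borinate 26, which adds to the aldehyde through a chair transition state to give the 7,8-anti adduct. The face is chosen by the chiral ligands on boron, because neither fragment has a controlling centre near C7 or C8, and the chloride is preferred to the bromide so that the dimethyl acetal is not cleaved.

Step 17
Reactants: 27 the (3R,4R) anti aldol of step 16
Product: 28 (1S)-1-{(3R,4R)-4-[(tert-butyldimethylsilyl)oxy]-5-[(2R)-5-ethyl-2-methyl-3-oxo-2,3-dihydrofuran-2-yl]-1,1-dimethoxy-2-oxopentan-3-yl}-N-methoxy-N-methyl-3-(4-methylpent-3-en-1-yl)cyclohex-3-ene-1-carboxamide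
Conditions: TBSOTf, 2,6-lutidine, CH2Cl2, −78 °C
Reagents that add atoms: tert-butyldimethylsilyl trifluoromethanesulfonate, CC(C)(C)[Si](C)(C)OS(=O)(=O)C(F)(F)F
Why: Silylation of the aldol hydroxyl blocks O8, which could otherwise close onto C12 or undergo retro-aldol; the α-keto acetal is deactivated towards the silyl triflate at low temperature.

Step 18
Reactants: 28 the 8-O-silyl keto amide of step 17
Product: 30 (3R,4S,5S)-4-{(1R)-1-[(tert-butyldimethylsilyl)oxy]-2-[(2R)-5-ethyl-2-methyl-3-oxo-2,3-dihydrofuran-2-yl]ethyl}-3-(dimethoxymethyl)-7-(4-methylpent-3-en-1-yl)-2-oxaspiro[4.5]dec-7-en-1-one, via hydroxy amide 29 (not isolated)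
Conditions: (R)-B-methyl-CBS oxazaborolidine [(R)-1-methyl-3,3-diphenyltetrahydro-1H,3H-pyrrolo[1,2-c][1,3,2]oxazaborole] (0.3 equiv), catecholborane, toluene, −78 → −40 °C; MeOH; then PPTS (cat.), toluene, 50 °C
Reagents that add atoms: none
Why: Corey–Bakshi–Shibata reduction: with C7 as the large and the acetal carbon as the small substituent, the catalyst should deliver hydride to the face that places O6 anti to C11 and 1,3-syn to O8. The γ-hydroxy Weinreb amide 29 then lactonises with retention at C6, helped by the quaternary C11, giving the cis-lactone.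

Step 19
Reactants: 30 the lactone acetal of step 18
Product: 31 (3R,4S,5S)-4-{(1R)-1-[(tert-butyldimethylsilyl)oxy]-2-[(2R)-5-ethyl-2-methyl-3-oxo-2,3-dihydrofuran-2-yl]ethyl}-7-(4-methylpent-3-en-1-yl)-1-oxo-2-oxaspiro[4.5]dec-7-ene-3-carbaldehyde
Conditions: PPTS, acetone–H2O (10:1), 55 °C
Reagents that add atoms: water, O
Why: Hydrolysis of the dimethyl acetal with a weak acid that should leave the secondary silyl ether, the lactone and the 1,5-diene intact; the aldehyde is used at once.

Step 20
Reactants: 31 the lactone aldehyde of step 19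
Product: 33 macrocyclic C5 aldol of 31 (8-O-silyl ether; C4 and C5 epimers), via lithium dienolate 32 (not isolated)
Conditions: LiN(SiMe3)2 (1.1 equiv), THF, −78 °C, high dilution (slow addition of 31); AcOH at −78 °C
Reagents that add atoms: none
Why: Intramolecular vinylogous aldol addition: the 5-ethylfuranone is deprotonated at C4 and the dienolate attacks the C5 aldehyde through C4, closing the nine-membered oxacycle. The lactone has no α-hydrogen, and closures of this type are known for 3(2H)-furanones in related medium-ring lactones.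

Step 21
Reactants: 33 the macrocyclic aldol of step 20
Product: 35 8-O-tert-butyldimethylsilyl ether of 36 with the (4Z)-dienone, via mesylate 34 (not isolated)
Conditions: MsCl, Et3N, CH2Cl2, 0 °C; then DBU, rt
Reagents that add atoms: none
Why: Mesylation and E1cB elimination through the vinylogously acidic C4–H; both C4/C5 epimers converge, and the nine-membered ring fused to furanone and lactone should admit only the Z alkene.

Step 22
Reactants: 35 the silyl ether dienone of step 21
Product: 36 (4Z,6S,7R,8R,10R,11S)-8-hydroxy compound (the target without its angeloyl group)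
Conditions: HF·pyridine, pyridine, THF, 0 °C → rt
Reagents that add atoms: none
Why: Fluoride cleavage of the silyl ether under buffered, weakly acidic conditions; no alkoxide is formed, so the lactone should not migrate to O8 and the dienone is not attacked.

Step 23
Reactants: 36 the 8-hydroxy compound of step 22; 37 angelic acid
Product: 39 the target, via mixed anhydride 38 (not isolated)
Conditions: 37, 2,4,6-trichlorobenzoyl chloride, Et3N, toluene, rt; then 36, 80 °C
Reagents that add atoms: none
Why: Yamaguchi-type esterification through the mixed anhydride without a nucleophilic catalyst, a known way to make angelates of hindered alcohols without isomerisation to the tiglate.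

## Compound list

1 | ethyl pyruvate | CCOC(=O)C(C)=O | starting material
2 | but-1-yne | CCC#C | starting material
3 | ethyl (2R)-2-hydroxy-2-methylhex-3-ynoate | CCC#C[C@@](C)(O)C(=O)OCC | intermediate
4 | (2R)-2-hydroxy-N-methoxy-N,2-dimethylhex-3-ynamide | CCC#C[C@@](C)(O)C(=O)N(C)OC | intermediate
5 | (1,3-dioxolan-2-ylmethyl)magnesium bromide | Br[Mg]CC1OCCO1 | starting material
6 | (3R)-1-(1,3-dioxolan-2-yl)-3-hydroxy-3-methylhept-4-yn-2-one | CCC#C[C@@](C)(O)C(=O)CC1OCCO1 | intermediate
7 | (2R)-2-(1,3-dioxolan-2-ylmethyl)-5-ethyl-2-methylfuran-3(2H)-one | O1CCOC1C[C@@]2(C)OC(CC)=CC2=O | intermediate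
8 | [(2R)-5-ethyl-2-methyl-3-oxo-2,3-dihydrofuran-2-yl]acetaldehyde | O=CC[C@@]1(C)OC(CC)=CC1=O | intermediate
9 | 5-bromo-2-methylpent-2-ene | CC(C)=CCCBr | starting material
10 | prop-2-yn-1-ol | C#CCO | starting material
11 | (4-methylpent-3-en-1-yl)magnesium bromide | CC(C)=CCC[Mg]Br | intermediate
12 | 6-methyl-2-methylidenehept-5-en-1-ol | C=C(CO)CCC=C(C)C | intermediate
13 | 2-(bromomethyl)-6-methylhepta-1,5-diene | C=C(CBr)CCC=C(C)C | intermediate
14 | (5R)-5-[(trityloxy)methyl]oxolan-2-one | O=C1CC[C@H](COC(c2ccccc2)(c2ccccc2)c2ccccc2)O1 | starting material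
15 | 4-iodobut-1-ene | C=CCCI | starting material
16 | lithium enolate of 14 | [Li]OC1=CC[C@H](COC(c2ccccc2)(c2ccccc2)c2ccccc2)O1 | intermediate
17 | (5R)-3-(but-3-en-1-yl)-5-[(trityloxy)methyl]oxolan-2-one (C3 epimers) | O=C1C(CCC=C)C[C@H](COC(c2ccccc2)(c2ccccc2)c2ccccc2)O1 | intermediate
18 | lithium enolate of 17 | [Li]OC1=C(CCC=C)C[C@H](COC(c2ccccc2)(c2ccccc2)c2ccccc2)O1 | intermediate
19 | (3S,5R)-3-(but-3-en-1-yl)-3-(6-methyl-2-methylidenehept-5-en-1-yl)-5-[(trityloxy)methyl]oxolan-2-one | O=C1[C@@](CCC=C)(CC(=C)CCC=C(C)C)C[C@H](COC(c2ccccc2)(c2ccccc2)c2ccccc2)O1 | intermediate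
20 | (3R,5S)-7-(4-methylpent-3-en-1-yl)-3-[(trityloxy)methyl]-2-oxaspiro[4.5]dec-7-en-1-one | C(OC(c3ccccc3)(c3ccccc3)c3ccccc3)[C@@H]1OC(=O)[C@]2(CCC=C(CCC=C(C)C)C2)C1 | intermediate
21 | (3R,5S)-3-(hydroxymethyl)-7-(4-methylpent-3-en-1-yl)-2-oxaspiro[4.5]dec-7-en-1-one | OC[C@@H]1OC(=O)[C@]2(CCC=C(CCC=C(C)C)C2)C1 | intermediate
22 | (3R,5S)-7-(4-methylpent-3-en-1-yl)-1-oxo-2-oxaspiro[4.5]dec-7-ene-3-carbaldehyde | O=C[C@@H]1OC(=O)[C@]2(CCC=C(CCC=C(C)C)C2)C1 | intermediate
23 | (3R,5S)-3-(dimethoxymethyl)-7-(4-methylpent-3-en-1-yl)-2-oxaspiro[4.5]dec-7-en-1-one | COC(OC)[C@@H]1OC(=O)[C@]2(CCC=C(CCC=C(C)C)C2)C1 | intermediate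
24 | (1S)-1-[(2R)-2-hydroxy-3,3-dimethoxypropyl]-N-methoxy-N-methyl-3-(4-methylpent-3-en-1-yl)cyclohex-3-ene-1-carboxamide | COC(OC)[C@H](O)C[C@]1(C(=O)N(C)OC)CCC=C(CCC=C(C)C)C1 | intermediate
25 | (1S)-1-(3,3-dimethoxy-2-oxopropyl)-N-methoxy-N-methyl-3-(4-methylpent-3-en-1-yl)cyclohex-3-ene-1-carboxamide | COC(OC)C(=O)C[C@]1(C(=O)N(C)OC)CCC=C(CCC=C(C)C)C1 | intermediate
26 | (E)-enol borinate of 25 bearing two [5-methyl-2-(propan-2-yl)cyclohexyl]methyl groups on boron (both of one hand, but written and drawn without stereodescriptors) | COC(OC)/C(OB(CC2CC(C)CCC2C(C)C)CC2CC(C)CCC2C(C)C)=C\[C@]1(C(=O)N(C)OC)CCC=C(CCC=C(C)C)C1 | intermediate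
27 | (1S)-1-{(3R,4R)-5-[(2R)-5-ethyl-2-methyl-3-oxo-2,3-dihydrofuran-2-yl]-4-hydroxy-1,1-dimethoxy-2-oxopentan-3-yl}-N-methoxy-N-methyl-3-(4-methylpent-3-en-1-yl)cyclohex-3-ene-1-carboxamide | COC(OC)C(=O)[C@@H]([C@H](O)C[C@@]1(C)OC(CC)=CC1=O)[C@]1(C(=O)N(C)OC)CCC=C(CCC=C(C)C)C1 | intermediate
28 | (1S)-1-{(3R,4R)-4-[(tert-butyldimethylsilyl)oxy]-5-[(2R)-5-ethyl-2-methyl-3-oxo-2,3-dihydrofuran-2-yl]-1,1-dimethoxy-2-oxopentan-3-yl}-N-methoxy-N-methyl-3-(4-methylpent-3-en-1-yl)cyclohex-3-ene-1-carboxamide | COC(OC)C(=O)[C@@H]([C@H](O[Si](C)(C)C(C)(C)C)C[C@@]1(C)OC(CC)=CC1=O)[C@]1(C(=O)N(C)OC)CCC=C(CCC=C(C)C)C1 | intermediate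
29 | (1S)-1-{(2R,3S,4R)-4-[(tert-butyldimethylsilyl)oxy]-5-[(2R)-5-ethyl-2-methyl-3-oxo-2,3-dihydrofuran-2-yl]-2-hydroxy-1,1-dimethoxypentan-3-yl}-N-methoxy-N-methyl-3-(4-methylpent-3-en-1-yl)cyclohex-3-ene-1-carboxamide | COC(OC)[C@H](O)[C@@H]([C@H](O[Si](C)(C)C(C)(C)C)C[C@@]1(C)OC(CC)=CC1=O)[C@]1(C(=O)N(C)OC)CCC=C(CCC=C(C)C)C1 | intermediate
30 | (3R,4S,5S)-4-{(1R)-1-[(tert-butyldimethylsilyl)oxy]-2-[(2R)-5-ethyl-2-methyl-3-oxo-2,3-dihydrofuran-2-yl]ethyl}-3-(dimethoxymethyl)-7-(4-methylpent-3-en-1-yl)-2-oxaspiro[4.5]dec-7-en-1-one | COC(OC)[C@@H]1OC(=O)[C@]2(CCC=C(CCC=C(C)C)C2)[C@@H]1[C@H](O[Si](C)(C)C(C)(C)C)C[C@@]1(C)OC(CC)=CC1=O | intermediate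
31 | (3R,4S,5S)-4-{(1R)-1-[(tert-butyldimethylsilyl)oxy]-2-[(2R)-5-ethyl-2-methyl-3-oxo-2,3-dihydrofuran-2-yl]ethyl}-7-(4-methylpent-3-en-1-yl)-1-oxo-2-oxaspiro[4.5]dec-7-ene-3-carbaldehyde | O=C[C@@H]1OC(=O)[C@]2(CCC=C(CCC=C(C)C)C2)[C@@H]1[C@H](O[Si](C)(C)C(C)(C)C)C[C@@]1(C)OC(CC)=CC1=O | intermediate
32 | lithium dienolate of 31 (furanone deprotonated at C4) | O=C[C@@H]1OC(=O)[C@]2(CCC=C(CCC=C(C)C)C2)[C@@H]1[C@H](O[Si](C)(C)C(C)(C)C)C[C@@]1(C)OC(=CC)C=C1O[Li] | intermediate
33 | macrocyclic aldol: 8-O-tert-butyldimethylsilyl 5-hydroxy-4,5-dihydro analogue of 36 (C4 and C5 epimers; C6, C7, C8, C10, C11 arranged as in 39) | CC(C)(C)[Si](C)(C)O[C@@H]1C[C@@]2(C)OC(=CC2=O)C(C)C(O)[C@@H]2OC(=O)[C@]3(CCC=C(CCC=C(C)C)C3)[C@@H]21 | intermediate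
34 | C5 methanesulfonate of 33 | CC(C)(C)[Si](C)(C)O[C@@H]1C[C@@]2(C)OC(=CC2=O)C(C)C(OS(C)(=O)=O)[C@@H]2OC(=O)[C@]3(CCC=C(CCC=C(C)C)C3)[C@@H]21 | intermediate
35 | 8-O-tert-butyldimethylsilyl ether of 36 ((4Z); C6, C7, C8, C10, C11 arranged as in 39) | CC(C)(C)[Si](C)(C)O[C@@H]1C[C@@]2(C)OC(=CC2=O)/C(C)=C\[C@@H]2OC(=O)[C@]3(CCC=C(CCC=C(C)C)C3)[C@@H]21 | intermediate
36 | (4Z,6S,7R,8R,10R,11S)-8-hydroxy-1-oxo-3,10-epoxygermacra-2,4-dien-6,12-olide with C11 spiro-fused to 3-(4-methylpent-3-en-1-yl)cyclohex-3-ene (C13 cis to C8) | O[C@@H]1C[C@@]2(C)OC(=CC2=O)/C(C)=C\[C@@H]2OC(=O)[C@]3(CCC=C(CCC=C(C)C)C3)[C@@H]21 | intermediate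
37 | angelic acid, (2Z)-2-methylbut-2-enoic acid | C/C=C(/C)C(=O)O | starting material
38 | angelic 2,4,6-trichlorobenzoic anhydride | C/C=C(/C)C(=O)OC(=O)c1c(Cl)cc(Cl)cc1Cl | intermediate
39 | target CNP0226905.2, the 8-O-angelate of 36, (4Z,6S,7R,8R,10R,11S) | C/C=C(/C)C(=O)O[C@@H]1C[C@@]2(C)OC(=CC2=O)/C(C)=C\[C@@H]2OC(=O)[C@]3(CCC=C(CCC=C(C)C)C3)[C@@H]21 | target

## Step count and least certain steps

Total step count: 23. Longest linear sequence: 17 steps (from 9 through steps 6, 7 and 9–23 to 39).

**Step 4 (key step).** The platinum-activated alkyne may be diverted by the acetal oxygens or by traces of water, and the catalyst may stall. Enantiopurity would erode if the methyl shift were not concerted with collapse of the cation. Chirality transfer by a migrating methyl in an open-chain ketol is untested.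
Fallback (sets out from 1, returns at 7): the C10 centre is made first, so no migration is needed. Ethyl pyruvate 1 undergoes the copper–bis(oxazoline)-catalysed Mukaiyama aldol addition (Cu(OTf)2, (R,R)-2,2′-isopropylidenebis(4-tert-butyl-2-oxazoline), THF, −78 °C) with 1-(ethylsulfanyl)-1-(trimethylsilyloxy)ethene, which gives the silylated thioester F1. Fukuyama reduction (Et3SiH, Pd/C, acetone) gives the aldehyde F2, and ethylene glycol with TsOH gives the dioxolane hydroxy ester F3 with loss of the silyl group. Weinreb amidation as in step 2 gives the amide F4, and lithium but-1-ynide (from 2 and n-BuLi) gives the α′-hydroxy ynone F5. Et2NH in EtOH then closes F5 to 7 by 5-endo conjugate addition of the tertiary hydroxyl to the ynone.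

**Step 16 (aldol union).** Enolisation of the neopentyl-type C7 methylene by the bulky boron chloride may be slow or give the wrong enolate geometry, the facial control by the boron ligands may be weak, and the free O8 may attack the amide carbonyl.
Fallback (sets out from 25, returns at 27): the C7 nucleophile is generated reductively instead of by deprotonation in the presence of a boron halide. 25 is brominated at C7 (LiN(i-Pr)2, then N-bromosuccinimide) to the α-bromo ketone F6. A chromium Reformatsky reaction of F6 (CrCl2, LiI cat., THF) with 8 should give the anti aldols regiospecifically. Without reagent control, 27 and its (3S,4S) diastereomer F7 would both form and would be separated by chromatography.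

**Step 18 (reduction and lactonisation).** Hydride delivery may follow the substrate (Felkin) preference of C7 and not the catalyst, which would give the C6 epimer and then the trans-lactone; the hindered ketone may also react slowly.
Fallback (sets out from 27, returns at 31): the free C8 hydroxyl directs the hydride. Narasaka–Prasad reduction of 27 (Et2BOMe, NaBH4, THF–MeOH, −78 °C) should give the syn-diol amide F8. CSA then closes O8 onto the C5 acetal and O6 onto the amide, giving the cis-fused bicyclic acetal–lactone F9, which tells the two hydroxyls apart. Aqueous acid gives the lactol F10, and NaBH4 gives the diol lactone F11. TBSOTf gives the bis-silyl ether F12, and HF·pyridine cleaves only the primary silyl ether to give the primary alcohol F13. Dess–Martin oxidation of this alcohol gives 31.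

**Step 20 (macrocyclisation).** The base may deprotonate the aldehyde α-carbon (C6 epimerisation, oligomerisation), the new C5 alkoxide may take over the lactone acyl group, and closure of the medium ring may be slow.
Fallback (sets out from 30, returns at 35): the ring is closed on the acetal under Lewis acid instead of on the free aldehyde under base. TBSOTf and Et3N convert the furanone of 30 into the silyl dienol ether F14. BF3·OEt2 at −78 °C ionises the dimethyl acetal, and the dienol ether attacks C5 through C4 (intramolecular vinylogous Mukaiyama addition), giving the C5 methyl ether macrocycle F15. DBU then eliminates methanol from this ether to give 35.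

## Further compounds

F1 | step 4 | S-ethyl (3R)-4-ethoxy-3-methyl-4-oxo-3-[(trimethylsilyl)oxy]butanethioate | CCOC(=O)[C@](C)(O[Si](C)(C)C)CC(=O)SCC
F2 | step 4 | ethyl (2R)-2-methyl-4-oxo-2-[(trimethylsilyl)oxy]butanoate | CCOC(=O)[C@](C)(O[Si](C)(C)C)CC=O
F3 | step 4 | ethyl (2R)-3-(1,3-dioxolan-2-yl)-2-hydroxy-2-methylpropanoate | CCOC(=O)[C@](C)(O)CC1OCCO1
F4 | step 4 | (2R)-3-(1,3-dioxolan-2-yl)-2-hydroxy-N-methoxy-N,2-dimethylpropanamide | CON(C)C(=O)[C@](C)(O)CC1OCCO1
F5 | step 4 | (2R)-1-(1,3-dioxolan-2-yl)-2-hydroxy-2-methylhept-4-yn-3-one | CCC#CC(=O)[C@](C)(O)CC1OCCO1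
F6 | step 16 | (1R)-1-(1-bromo-3,3-dimethoxy-2-oxopropyl)-N-methoxy-N-methyl-3-(4-methylpent-3-en-1-yl)cyclohex-3-ene-1-carboxamide (C7 epimers) | COC(OC)C(=O)C(Br)[C@]1(C(=O)N(C)OC)CCC=C(CCC=C(C)C)C1
F7 | step 16 | (3S,4S) diastereomer of 27 | COC(OC)C(=O)[C@H]([C@@H](O)C[C@@]1(C)OC(CC)=CC1=O)[C@]1(C(=O)N(C)OC)CCC=C(CCC=C(C)C)C1
F8 | step 18 | syn-diol amide (C6 alcohol of 27, C6 and C8 oxygens 1,3-syn) | COC(OC)[C@H](O)[C@@H]([C@H](O)C[C@@]1(C)OC(CC)=CC1=O)[C@]1(C(=O)N(C)OC)CCC=C(CCC=C(C)C)C1
F9 | step 18 | cis-fused bicyclic acetal–lactone (O8–C5 methyl furanoside, O6–C12 lactone; C5 anomers) | COC1O[C@H](C[C@@]2(C)OC(CC)=CC2=O)[C@@H]2[C@H]1OC(=O)[C@]23CCC=C(CCC=C(C)C)C3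
F10 | step 18 | lactol of F9 | OC1O[C@H](C[C@@]2(C)OC(CC)=CC2=O)[C@@H]2[C@H]1OC(=O)[C@]23CCC=C(CCC=C(C)C)C3
F11 | step 18 | diol lactone (C5 primary alcohol, C8 secondary alcohol) | OC[C@@H]1OC(=O)[C@]2(CCC=C(CCC=C(C)C)C2)[C@@H]1[C@H](O)C[C@@]1(C)OC(CC)=CC1=O
F12 | step 18 | bis(tert-butyldimethylsilyl) ether of F11 | CC(C)(C)[Si](C)(C)OC[C@@H]1OC(=O)[C@]2(CCC=C(CCC=C(C)C)C2)[C@@H]1[C@H](O[Si](C)(C)C(C)(C)C)C[C@@]1(C)OC(CC)=CC1=O
F13 | step 18 | primary alcohol, 8-O-tert-butyldimethylsilyl ether of F11 | OC[C@@H]1OC(=O)[C@]2(CCC=C(CCC=C(C)C)C2)[C@@H]1[C@H](O[Si](C)(C)C(C)(C)C)C[C@@]1(C)OC(CC)=CC1=O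
F14 | step 20 | silyl dienol ether of 30 (C1–O-silyl, exocyclic C3=C4) | COC(OC)[C@@H]1OC(=O)[C@]2(CCC=C(CCC=C(C)C)C2)[C@@H]1[C@H](O[Si](C)(C)C(C)(C)C)C[C@@]1(C)OC(=CC)C=C1O[Si](C)(C)C(C)(C)C
F15 | step 20 | C5 methyl ether macrocycle (5-methoxy-4,5-dihydro analogue of 35; C4 and C5 epimers) | CC(C)(C)[Si](C)(C)O[C@@H]1C[C@@]2(C)OC(=CC2=O)C(C)C(OC)[C@@H]2OC(=O)[C@]3(CCC=C(CCC=C(C)C)C3)[C@@H]21
A1 | alternative 1 | spirolactone with the homoprenyl cyclohexene and the C8 silyloxybutenyl chain | CC(C)(C)[Si](C)(C)O[C@H](CC=C)[C@@H]2COC(=O)[C@]23CCC=C(CCC=C(C)C)C3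
A2 | alternative 2 | 1-hydroxy-3,10-oxa-bridged dienol ether with α-methylene lactone and C8 angelate | C/C=C(/C)C(=O)O[C@@H]1C[C@@]2(C)OC(=C[C@@H]2O)/C(C)=C\[C@@H]2OC(=O)C(=C)[C@@H]21
A3 | alternative 2 | myrcene | CC(C)=CCCC(=C)C=C
A4 | alternative 3 | methyl 2-[(2R)-5-[(2Z)-4-(tert-butyldimethylsilyloxy)but-2-en-2-yl]-2-methyl-3-oxo-2,3-dihydrofuran-2-yl]acetate | COC(=O)C[C@@]1(C)OC(=CC1=O)/C(C)=C\CO[Si](C)(C)C(C)(C)C
A5 | alternative 3 | carbon monoxide | [C-]#[O+]
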